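**Retrosynthetic overview**
- The target is cut at the C15–O ester bond into halim-1(10)-en-15-oic acid and (R)-glycidyl acetate (epoxide opening at the terminal carbon); the acid comes from its 11E-diene methyl ester by alkene hydrogenation and saponification.
- Key disconnection C9–C10: the vinylic C10 of the ring A C1=C10 alkene is bonded to quaternary C9 of ring B, the pattern left when a C10 vinylpalladium adds 6-exo to the methyl-bearing carbon of a tethered (E)-C9=C11 alkene. Ring A is bought; ring B closes last.
- The vinyl triflate comes from a (5S)-2-alkyl-3,3-dimethylcyclohexanone (kinetic triflation), this from an allyl enol carbonate (enantioselective decarboxylative protonation sets C5), and this from a 2-alkyl-3-methylcyclohexenone plus Me2CuLi (C4 gem-dimethyl).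
- The enone comes from 2-iodo-3-methylcyclohexenone and the C6–C15 alkyl iodide (Negishi coupling, C5–C6); the alkyl iodide from a C6–C11 (E)-alkenyl iodide and methyl (S)-4-iodo-3-methylbutanoate (Negishi coupling, C11–C12).
- The alkenyl iodide comes from (R)-α-methyl-γ-butyrolactone (C8; alkynylation, carboalumination–iodination); the iodo ester from methyl hydrogen (R)-3-methylglutarate (C13).

Key step: step 13

Assumption: atoms carry halimane numbers (C1–C20) throughout; the ligand antipodes named in steps 1 and 13 are assigned by analogy with the closest known substrates, and the mirror-image ligand is used if the sense of induction proves opposite; in step 11 the ligand antipode that leads to 5S is assigned by a test reaction.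

**Route**

Step 1
Reactants: 1 α-methylene-γ-butyrolactone (3-methylideneoxolan-2-one)
Product: 2 (3R)-3-methyloxolan-2-one [(R)-α-methyl-γ-butyrolactone]
Conditions: H2 (100 bar), Ru(OAc)2[(S)-BINAP] (0.5 mol%), CH2Cl2, 50 °C
Reagents that add atoms: none
Why: Ru–BINAP asymmetric hydrogenation of an exocyclic alkene bound through the neighbouring lactone carbonyl is an established reaction of this very substrate and sets C8 by delivery of hydrogen to one alkene face.

Step 2
Reactants: 2 (3R)-3-methyloxolan-2-one
Product: 3 (3R)-3-methyloxolan-2-ol (lactol, both anomers)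
Conditions: i-Bu2AlH (1.1 equiv), CH2Cl2, −78 °C; MeOH, then aq. potassium sodium tartrate
Reagents that add atoms: none
Why: Partial reduction of a γ-lactone with i-Bu2AlH stops at the lactol because the aluminium hemiacetal is stable at −78 °C, and C8 is not touched.

Step 3
Reactants: 3 (3R)-3-methyloxolan-2-ol
Product: 4 (3R)-3-methylpent-4-yn-1-ol
Conditions: dimethyl (1-diazo-2-oxopropyl)phosphonate (1.5 equiv), K2CO3 (2.5 equiv), MeOH, 0 °C → rt
Reagents that add atoms: dimethyl (1-diazo-2-oxopropyl)phosphonate, COP(=O)(OC)C(=[N+]=[N-])C(C)=O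
Why: Seyferth–Gilbert homologation in its Ohira–Bestmann form acts on the open hydroxy aldehyde tautomer of the lactol under carbonate in methanol, mild enough that the α-stereocentre C8 should survive.

Step 4
Reactants: 4 (3R)-3-methylpent-4-yn-1-ol
Product: 6 (3R,4E)-5-iodo-3,4-dimethylpent-4-en-1-ol, via alkenylalane 5 (not isolated)
Conditions: AlMe3 (3.0 equiv), Cp2ZrCl2 (0.25 equiv), CH2Cl2, 0 °C → rt; then I2, THF, −30 → 0 °C
Reagents that add atoms: trimethylaluminium, C[Al](C)C; iodine, II
Why: Negishi zirconium-catalysed carboalumination adds methyl (C20) and aluminium syn across the terminal alkyne with methyl on the internal carbon, and iodinolysis with retention gives the (E)-alkenyl iodide, the hydroxyl being carried as its aluminium alkoxide.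

Step 5
Reactants: 7 methyl hydrogen (R)-3-methylglutarate [(3R)-5-methoxy-3-methyl-5-oxopentanoic acid]
Product: 8 methyl (3S)-4-iodo-3-methylbutanoate
Conditions: PhI(OAc)2, I2, PhCl, hν (tungsten lamp), 80 °C
Reagents that add atoms: iodine, II
Why: Hunsdiecker-type iododecarboxylation under Suárez conditions (acyl hypoiodite homolysis, loss of CO2, iodine transfer to the primary radical) removes the acid carbon without touching C13, whose descriptor changes to S only through the priority order.

Step 6
Reactants: 8 methyl (3S)-4-iodo-3-methylbutanoate; 6 (3R,4E)-5-iodo-3,4-dimethylpent-4-en-1-ol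
Product: 10 methyl (3R,5E,7R)-9-hydroxy-3,6,7-trimethylnon-5-enoate, via alkylzinc iodide 9 (not isolated)
Conditions: 8, Zn dust (activated with BrCH2CH2Br and Me3SiCl), THF, 40 °C; then 6 (0.45 equiv), Pd(OAc)2 (3 mol%), SPhos (6 mol%), THF, rt
Reagents that add atoms: none
Why: Negishi sp3–sp2 cross-coupling of an ester-bearing primary alkylzinc iodide with an alkenyl iodide keeps the alkene geometry and tolerates the free hydroxyl when the zinc reagent is used in excess.

Step 7
Reactants: 10 methyl (3R,5E,7R)-9-hydroxy-3,6,7-trimethylnon-5-enoate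
Product: 11 methyl (3R,5E,7R)-9-iodo-3,6,7-trimethylnon-5-enoate
Conditions: I2, PPh3, imidazole, CH2Cl2, 0 °C → rt
Reagents that add atoms: iodine, II
Why: Appel-type iodination converts the unhindered primary alcohol into the iodide by SN2 displacement of the oxyphosphonium group and leaves ester, alkene and both stereocentres alone.

Step 8
Reactants: 12 3-methylcyclohex-2-en-1-one
Product: 13 2-iodo-3-methylcyclohex-2-en-1-one
Conditions: I2 (2 equiv), pyridine/CH2Cl2, 0 °C → rt
Reagents that add atoms: iodine, II
Why: α-Iodination of an enone by the Baylis–Hillman-type sequence (pyridine conjugate addition, iodination of the enolate, elimination of pyridine) gives the 2-iodoenone.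

Step 9
Reactants: 11 methyl (3R,5E,7R)-9-iodo-3,6,7-trimethylnon-5-enoate; 13 2-iodo-3-methylcyclohex-2-en-1-one
Product: 15 methyl (3R,5E,7R)-3,6,7-trimethyl-9-(2-methyl-6-oxocyclohex-1-en-1-yl)non-5-enoate, via alkylzinc iodide 14 (not isolated)
Conditions: 11, Zn dust (activated), THF, 40 °C; then 13, PdCl2(dppf) (5 mol%), THF/DMA, 40 °C
Reagents that add atoms: none
Why: Zinc insertion into the primary iodide followed by Negishi coupling with an α-iodoenone is a regiospecific α-alkylation of the enone that forms C5–C6 without any enolate alkylation next to the future gem-dimethyl carbon.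

Step 10
Reactants: 15 methyl (3R,5E,7R)-3,6,7-trimethyl-9-(2-methyl-6-oxocyclohex-1-en-1-yl)non-5-enoate
Product: 17 methyl (3R,5E,7R)-9-(6,6-dimethyl-2-{[(prop-2-en-1-yloxy)carbonyl]oxy}cyclohex-1-en-1-yl)-3,6,7-trimethylnon-5-enoate, via lithium enolate 16 (not isolated)
Conditions: Me2CuLi (2.6 equiv, from CuI and MeLi), Et2O, −20 → 0 °C; then TMEDA, allyl chloroformate (6 equiv), THF, −78 → 0 °C
Reagents that add atoms: lithium dimethylcuprate, [Li+].C[Cu-]C; allyl chloroformate, C=CCOC(Cl)=O
Why: Conjugate addition of the Gilman cuprate to the β-methyl enone builds the C4 gem-dimethyl group and a regiodefined C5=C10 enolate, which the chloroformate acylates on oxygen because its carbon terminus is flanked by a quaternary carbon (any C-acylated allyl β-keto ester converges on the same ketone in step 11), while the methyl ester is inert to the cuprate at this temperature.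

Step 11
Reactants: 17 methyl (3R,5E,7R)-9-(6,6-dimethyl-2-{[(prop-2-en-1-yloxy)carbonyl]oxy}cyclohex-1-en-1-yl)-3,6,7-trimethylnon-5-enoate
Product: 18 methyl (3R,5E,7R)-9-[(1S)-2,2-dimethyl-6-oxocyclohexyl]-3,6,7-trimethylnon-5-enoate
Conditions: Pd(OAc)2 (10 mol%), t-BuPHOX (12.5 mol%, the antipode that furnishes the 5S ketone), HCO2H (5 equiv), 4 Å molecular sieves, 1,4-dioxane, 40 °C
Reagents that add atoms: none
Why: Palladium-catalysed decarboxylative enantioselective protonation: zerovalent palladium ionises the allyl carbonate, loss of CO2 leaves a palladium enolate held by the chiral PHOX ligand, formic acid protonates C5 on one face (setting 5S) and formate reduces the allyl group to propene.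

Step 12
Reactants: 18 methyl (3R,5E,7R)-9-[(1S)-2,2-dimethyl-6-oxocyclohexyl]-3,6,7-trimethylnon-5-enoate
Product: 20 methyl (3R,5E,7R)-9-[(1S)-6,6-dimethyl-2-(triflyloxy)cyclohex-2-en-1-yl]-3,6,7-trimethylnon-5-enoate (methyl 10-trifloxy-9,10-secohalima-1(10),9(11)E-dien-15-oate), via potassium enolate 19 (not isolated)
Conditions: KN(SiMe3)2 (1.1 equiv), THF, −78 °C (ketone added to base); then PhNTf2 (1.2 equiv), −78 → 0 °C
Reagents that add atoms: N-phenylbis(trifluoromethanesulfonimide), O=S(=O)(N(c1ccccc1)S(=O)(=O)C(F)(F)F)C(F)(F)F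
Why: Kinetic deprotonation by the bulky amide takes a proton from the open C1 methylene and not the tertiary C5–H next to the gem-dimethyl carbon (the ketone is also far more acidic than the ester), and O-triflation of the enolate fixes the C1=C10 enol triflate without epimerising C5.

Step 13
Reactants: 20 methyl 10-trifloxy-9,10-secohalima-1(10),9(11)E-dien-15-oate
Product: 21 methyl (5S,8R,9S,13S)-halima-1(10),11E-dien-15-oate
Conditions: Pd(OAc)2 (10 mol%), (R)-BINAP (20 mol%), K2CO3 (3 equiv), toluene, 80 °C
Reagents that add atoms: none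
Why: Zerovalent palladium (formed from Pd(OAc)2 and BINAP) inserts into the C10–OTf bond, the cationic divalent vinylpalladium binds the tethered (E)-C9=C11 alkene and adds syn across it with C10 bonding to C9, and the C11–Pd species, which has β-hydrogens only on C12, eliminates to the (E)-C11=C12 alkene while the triflate carbon stays C10 of the untouched C1=C10 alkene. The closest known reaction type is the intramolecular Heck cyclisation of vinyl or aryl triflates onto trisubstituted alkenes that creates quaternary carbons with Pd(OAc)2/BINAP. Ring B closes in the 6-exo-trig mode, since 7-endo attack at C11 would need the larger ring and would put palladium on the fully substituted C9. The new stereocentre C9 is fixed by the alkene face that C10 reaches: in the chair-like transition state C4 must stay near the plane of the ring A alkene so that H5 is axial, the palladium-bound C11 sits pseudo-axial and syn to H5, and the C8 methyl takes the equatorial site, which places C20 trans to C17 as the target requires; (R)-BINAP is proposed as the ligand that reinforces this substrate preference. The step needs exo regioselectivity, this facial selectivity and no migration of the new alkene toward C13; the tether length, the C5 and C8 stereocentres and fast removal of the palladium hydride by carbonate are relied on for these. The triflate already opens the cationic pathway, so no silver salt is needed.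

Step 14
Reactants: 21 methyl (5S,8R,9S,13S)-halima-1(10),11E-dien-15-oate
Product: 22 methyl (5S,8R,9R,13R)-halim-1(10)-en-15-oate
Conditions: H2 (4 bar), RhCl(PPh3)3 (10 mol%), toluene/EtOH (1:1), 40 °C
Reagents that add atoms: none
Why: Homogeneous hydrogenation with RhCl(PPh3)3 reduces the 1,2-disubstituted C11=C12 alkene much faster than the trisubstituted C1=C10 alkene, which is shielded by C9 and C5, and is not expected to isomerise the alkene toward C13 (the C9 and C13 descriptors change only through the priority order).

Step 15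
Reactants: 22 methyl (5S,8R,9R,13R)-halim-1(10)-en-15-oate
Product: 23 (5S,8R,9R,13R)-halim-1(10)-en-15-oic acid
Conditions: LiOH·H2O (5 equiv), THF/MeOH/H2O (3:1:1), 40 °C; then 1 M HCl to pH 3, 0 °C
Reagents that add atoms: lithium hydroxide, [Li+].[OH-]
Why: Saponification of the unhindered methyl ester with hydroxide, in which the nearest stereocentre C13 is β to the carbonyl and cannot epimerise.

Step 16
Reactants: 24 (S)-glycidol [(2S)-oxiran-2-ylmethanol]
Product: 25 (R)-glycidyl acetate [(2R)-oxiran-2-ylmethyl acetate]
Conditions: Ac2O (1.2 equiv), Et3N (1.5 equiv), DMAP (5 mol%), CH2Cl2, 0 °C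
Reagents that add atoms: acetic anhydride, CC(=O)OC(C)=O
Why: DMAP-catalysed O-acetylation of the primary alcohol leaves the epoxide and its stereocentre untouched, the descriptor becoming R only because the priority order changes.

Step 17
Reactants: 23 (5S,8R,9R,13R)-halim-1(10)-en-15-oic acid; 25 (R)-glycidyl acetate
Product: 26 (2S)-3-acetoxy-2-hydroxypropyl (5S,8R,9R,13R)-halim-1(10)-en-15-oate (target)
Conditions: 25 (1.5 equiv), n-Bu4NBr (10 mol%), toluene, 90 °C
Reagents that add atoms: none
Why: Halide-catalysed addition of a carboxylic acid to a glycidyl ester, in which the carboxylate attacks the unsubstituted epoxide carbon so that the stereocentre is not involved and ends as the (2S) secondary alcohol between the two acyloxymethyl groups.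

**Compound list**
1 | α-methylene-γ-butyrolactone (3-methylideneoxolan-2-one) | C=C1CCOC1=O | starting material
2 | (3R)-3-methyloxolan-2-one | O=C1[C@H](C)CCO1 | intermediate
3 | (3R)-3-methyloxolan-2-ol (anomers) | OC1[C@H](C)CCO1 | intermediate
4 | (3R)-3-methylpent-4-yn-1-ol | C#C[C@H](C)CCO | intermediate
5 | dimethylaluminium alkoxide of (3R,4E)-5-(dimethylalumanyl)-3,4-dimethylpent-4-en-1-ol | C[Al](C)/C=C(\C)[C@H](C)CCO[Al](C)C | intermediate (not isolated)
6 | (3R,4E)-5-iodo-3,4-dimethylpent-4-en-1-ol | I/C=C(\C)[C@H](C)CCO | intermediate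
7 | methyl hydrogen (R)-3-methylglutarate | COC(=O)C[C@H](C)CC(=O)O | starting material
8 | methyl (3S)-4-iodo-3-methylbutanoate | COC(=O)C[C@H](C)CI | intermediate
9 | [(2S)-4-methoxy-2-methyl-4-oxobutyl]zinc iodide | COC(=O)C[C@H](C)C[Zn]I | intermediate (not isolated)
10 | methyl (3R,5E,7R)-9-hydroxy-3,6,7-trimethylnon-5-enoate | COC(=O)C[C@H](C)C/C=C(\C)[C@H](C)CCO | intermediate
11 | methyl (3R,5E,7R)-9-iodo-3,6,7-trimethylnon-5-enoate | COC(=O)C[C@H](C)C/C=C(\C)[C@H](C)CCI | intermediate
12 | 3-methylcyclohex-2-en-1-one | CC1=CC(=O)CCC1 | starting material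
13 | 2-iodo-3-methylcyclohex-2-en-1-one | CC1=C(I)C(=O)CCC1 | intermediate
14 | [(3R,4E,7R)-9-methoxy-3,4,7-trimethyl-9-oxonon-4-en-1-yl]zinc iodide | COC(=O)C[C@H](C)C/C=C(\C)[C@H](C)CC[Zn]I | intermediate (not isolated)
15 | methyl (3R,5E,7R)-3,6,7-trimethyl-9-(2-methyl-6-oxocyclohex-1-en-1-yl)non-5-enoate | COC(=O)C[C@H](C)C/C=C(\C)[C@H](C)CCC1=C(C)CCCC1=O | intermediate
16 | lithium enolate of ketone 18 (C5=C10 enolate) | COC(=O)C[C@H](C)C/C=C(\C)[C@H](C)CCC1=C([O-])CCCC1(C)C.[Li+] | intermediate (not isolated)
17 | methyl (3R,5E,7R)-9-(6,6-dimethyl-2-{[(prop-2-en-1-yloxy)carbonyl]oxy}cyclohex-1-en-1-yl)-3,6,7-trimethylnon-5-enoate | COC(=O)C[C@H](C)C/C=C(\C)[C@H](C)CCC1=C(OC(=O)OCC=C)CCCC1(C)C | intermediate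
18 | methyl (3R,5E,7R)-9-[(1S)-2,2-dimethyl-6-oxocyclohexyl]-3,6,7-trimethylnon-5-enoate | COC(=O)C[C@H](C)C/C=C(\C)[C@H](C)CC[C@@H]1C(=O)CCCC1(C)C | intermediate
19 | potassium enolate of ketone 18 (C1=C10 enolate) | COC(=O)C[C@H](C)C/C=C(\C)[C@H](C)CC[C@@H]1C([O-])=CCCC1(C)C.[K+] | intermediate (not isolated)
20 | methyl 10-trifloxy-9,10-secohalima-1(10),9(11)E-dien-15-oate | COC(=O)C[C@H](C)C/C=C(\C)[C@H](C)CC[C@@H]1C(OS(=O)(=O)C(F)(F)F)=CCCC1(C)C | intermediate
21 | methyl (5S,8R,9S,13S)-halima-1(10),11E-dien-15-oate | COC(=O)C[C@H](C)/C=C/[C@@]1(C)C2=CCCC(C)(C)[C@@H]2CC[C@H]1C | intermediate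
22 | methyl (5S,8R,9R,13R)-halim-1(10)-en-15-oate | COC(=O)C[C@H](C)CC[C@@]1(C)C2=CCCC(C)(C)[C@@H]2CC[C@H]1C | intermediate
23 | (5S,8R,9R,13R)-halim-1(10)-en-15-oic acid | OC(=O)C[C@H](C)CC[C@@]1(C)C2=CCCC(C)(C)[C@@H]2CC[C@H]1C | intermediate
24 | (S)-glycidol | OC[C@H]1CO1 | starting material
25 | (R)-glycidyl acetate | CC(=O)OC[C@H]1CO1 | intermediate
26 | (2S)-3-acetoxy-2-hydroxypropyl (5S,8R,9R,13R)-halim-1(10)-en-15-oate | CC(=O)OC[C@H](O)COC(=O)C[C@H](C)CC[C@@]1(C)C2=CCCC(C)(C)[C@@H]2CC[C@H]1C | target

**Step count**
Total: 17 steps. Longest linear sequence: 14 steps (1–4, 6, 7, 9–15, 17).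

**Steps most likely to fail**

Step 13 (Heck ring closure). The palladium hydride formed after ring closure may re-add to the new C11=C12 alkene and walk it toward C13, which would erase the C13 configuration. The single C8 methyl may also discriminate the two faces of C9 only weakly, or insertion into the trisubstituted alkene may be too slow. The fallback sets out from 7, 13 and 8 and returns to the route at 22; it closes ring B by an enolate–triflate coupling and makes C9 quaternary afterwards by alkylation.
- BH3·SMe2 reduces the acid of 7 to methyl (3R)-5-hydroxy-3-methylpentanoate F1, and PPh3/I2/imidazole gives methyl (3S)-5-iodo-3-methylpentanoate F2.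
- Zinc insertion and Negishi coupling with 13, as in step 9, gives methyl (3R)-3-methyl-5-(2-methyl-6-oxocyclohex-1-en-1-yl)pentanoate F3.
- Me2CuLi and then allyl chloroformate, as in step 10, gives the allyl enol carbonate F4; decarboxylative protonation as in step 11 gives the (1S)-ketone F5; triflation as in step 12 gives the enol triflate F6.
- Pd2(dba)3/P(t-Bu)3 with LiN(SiMe3)2 in toluene joins the ester enolate carbon C9 to the C10 triflate (intramolecular α-alkenylation of an ester) to give the bicyclic ester F7 as C9 epimers.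
- LiN(i-Pr)2 and then MeI methylate the dienolate of F7 at C9 on the face away from the neighbouring C8 methyl, which sits pseudo-axial to avoid allylic strain with the enolate; this gives the quaternary ester F8 with C20 trans to C17.
- i-Bu2AlH at −78 °C gives the aldehyde F9.
- The phosphonium iodide F10, made from 8 and PPh3, is converted into its ylide with NaN(SiMe3)2 and condensed with F9 (Wittig) to give methyl (5S,8R,9S,13S)-halima-1(10),11Z-dien-15-oate F11, which is hydrogenated under the conditions of step 14 to 22.

Step 11 (enantioselective protonation). Protonation of the congested tetrasubstituted palladium enolate may discriminate its faces poorly, so that the C5 epimer travels on as a diastereomer, or C-allylation may compete with protonation. The fallback sets out from 15 and returns at 18. Me2CuLi is added to 15 in the presence of Me3SiCl to give the trimethylsilyl enol ether F12. This is protonated at −78 °C in toluene by the Lewis-acid-assisted chiral Brønsted acid formed from SnCl4 and the enantiomer of BINOL monomethyl ether that delivers 5S (enantioselective protonation of a silyl enol ether), which should react with the enol ether far faster than with the isolated trisubstituted alkene, to give 18.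

Step 17 (epoxide opening). The carboxylate may attack the internal epoxide carbon, or acyl groups may migrate between the primary and secondary oxygens at 90 °C, giving regioisomeric diacylglycerols. The fallback sets out from 23 and returns at 26. Acid 23 is esterified with (R)-solketal (EDC·HCl, DMAP, CH2Cl2) to give the acetonide ester F13. The acetonide is removed with Me2BBr in CH2Cl2 at −50 °C, conditions that do not move the acyl group, to give the (2S)-2,3-dihydroxypropyl ester F14. The primary hydroxyl alone is then acetylated with vinyl acetate and immobilised Candida antarctica lipase B to give 26.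

**Further compounds**
F1 | step 13 | methyl (3R)-5-hydroxy-3-methylpentanoate | COC(=O)C[C@H](C)CCO
F2 | step 13 | methyl (3S)-5-iodo-3-methylpentanoate | COC(=O)C[C@H](C)CCI
F3 | step 13 | methyl (3R)-3-methyl-5-(2-methyl-6-oxocyclohex-1-en-1-yl)pentanoate | COC(=O)C[C@H](C)CCC1=C(C)CCCC1=O
F4 | step 13 | methyl (3R)-5-(6,6-dimethyl-2-{[(prop-2-en-1-yloxy)carbonyl]oxy}cyclohex-1-en-1-yl)-3-methylpentanoate | COC(=O)C[C@H](C)CCC1=C(OC(=O)OCC=C)CCCC1(C)C
F5 | step 13 | methyl (3R)-5-[(1S)-2,2-dimethyl-6-oxocyclohexyl]-3-methylpentanoate | COC(=O)C[C@H](C)CC[C@@H]1C(=O)CCCC1(C)C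
F6 | step 13 | methyl (3R)-5-[(1S)-6,6-dimethyl-2-(triflyloxy)cyclohex-2-en-1-yl]-3-methylpentanoate | COC(=O)C[C@H](C)CC[C@@H]1C(OS(=O)(=O)C(F)(F)F)=CCCC1(C)C
F7 | step 13 | methyl (2R,4aS)-2,5,5-trimethyl-1,2,3,4,4a,5,6,7-octahydronaphthalene-1-carboxylate (C1 epimers; C1 is halimane C9) | COC(=O)C1C2=CCCC(C)(C)[C@@H]2CC[C@H]1C
F8 | step 13 | methyl (1R,2R,4aS)-1,2,5,5-tetramethyl-1,2,3,4,4a,5,6,7-octahydronaphthalene-1-carboxylate | COC(=O)[C@@]1(C)C2=CCCC(C)(C)[C@@H]2CC[C@H]1C
F9 | step 13 | (1R,2R,4aS)-1,2,5,5-tetramethyl-1,2,3,4,4a,5,6,7-octahydronaphthalene-1-carbaldehyde | O=C[C@@]1(C)C2=CCCC(C)(C)[C@@H]2CC[C@H]1C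
F10 | step 13 | [(2S)-4-methoxy-2-methyl-4-oxobutyl]triphenylphosphonium iodide | COC(=O)C[C@H](C)C[P+](c1ccccc1)(c1ccccc1)c1ccccc1.[I-]
F11 | step 13 | methyl (5S,8R,9S,13S)-halima-1(10),11Z-dien-15-oate | COC(=O)C[C@H](C)/C=C\[C@@]1(C)C2=CCCC(C)(C)[C@@H]2CC[C@H]1C
F12 | step 11 | methyl (3R,5E,7R)-9-{6,6-dimethyl-2-[(trimethylsilyl)oxy]cyclohex-1-en-1-yl}-3,6,7-trimethylnon-5-enoate | COC(=O)C[C@H](C)C/C=C(\C)[C@H](C)CCC1=C(O[Si](C)(C)C)CCCC1(C)C
F13 | step 17 | [(4S)-2,2-dimethyl-1,3-dioxolan-4-yl]methyl (5S,8R,9R,13R)-halim-1(10)-en-15-oate | CC1(C)OC[C@@H](COC(=O)C[C@H](C)CC[C@@]2(C)C3=CCCC(C)(C)[C@@H]3CC[C@H]2C)O1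
F14 | step 17 | (2S)-2,3-dihydroxypropyl (5S,8R,9R,13R)-halim-1(10)-en-15-oate | OC[C@H](O)COC(=O)C[C@H](C)CC[C@@]1(C)C2=CCCC(C)(C)[C@@H]2CC[C@H]1C
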